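**Plan**
- Cuts: C8–H goes back to C8–Br (a blocking group). Ring C is cut at C4–C4a (Friedel–Crafts acylation) and at O1–C2 (phenoxide addition to an alkyne). The three-carbon bridge is cut at C3–C4, C2–C3 and C2–C1'.
- Forward: rings A and B are bought intact. Ring B is extended to an arylpropiolate by formylation, dibromo-olefination and acetylide acylation, and ring A is brominated. The halves are joined through O1, and ring C, the only ring made, is closed last at carbon.
- Enabling feature: the ring A carbon that becomes C4a lies between C8a (bearing O1) and C5 (bearing OMe) and is activated by both oxygens. Its faster rival C8 is a plain CH in the target, so it can hold a removable bromine. C2' and C6' of ring B are both methoxylated, so the activated acyl carbon has no other ring carbon to close on.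
- Stereochemistry: the target has no stereocentre. Only the enol ether geometry of the open precursor matters (O1 and C4 cis, Z). It comes from anti addition to the alkyne and corrects itself in acid.

Key step: step 7

Assumption: the C2–C1' axis is taken as freely rotating, so the target is treated as achiral, and the three starting materials are taken as catalogue chemicals.

Step 1
Reactants: 1 3,4-dimethoxyphenol
Product: 2 2-bromo-4,5-dimethoxyphenol
Conditions: NBS (1.0 equiv), CH2Cl2, −20 °C to 0 °C, dark
Reagents that add atoms: N-bromosuccinimide, O=C1CCC(=O)N1Br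
Why: Electrophilic aromatic bromination should go to the carbon ortho to the hydroxyl and para to the 3-methoxy group (the future C8), because the other ortho carbon is flanked by two oxygen substituents, and one equivalent of NBS in the cold limits dibromination and oxidation to the quinone.

Step 2
Reactants: 3 1,2,3,5-tetramethoxybenzene
Product: 5 2,3,4,6-tetramethoxybenzaldehyde, via aryl iminium chloride 4 (not isolated)
Conditions: POCl3 (1.2 equiv), DMF, 0 °C to rt; then ice-water
Reagents that add atoms: N,N-dimethylformamide, CN(C)C=O; water, O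
Why: In this Vilsmeier–Haack formylation the two free ring carbons are equivalent by symmetry and each has two ortho and one para methoxy donor, so the chloroiminium ion attacks readily, and iminium salt 4 deactivates the ring against a second attack until water releases the aldehyde.

Step 3
Reactants: 5 2,3,4,6-tetramethoxybenzaldehyde
Product: 6 1-(2,2-dibromoethenyl)-2,3,4,6-tetramethoxybenzene
Conditions: CBr4, PPh3, Zn dust (2 equiv each), CH2Cl2, rt, 24 h; then 5, rt
Reagents that add atoms: carbon tetrabromide, BrC(Br)(Br)Br
Why: This first stage of the Corey–Fuchs sequence is a Wittig-type olefination by Ph3P=CBr2 preformed with zinc, which forms C2–C3 and avoids Ph3PBr2, so the methyl ethers and the electron-rich ring are spared.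

Step 4
Reactants: 6 1-(2,2-dibromoethenyl)-2,3,4,6-tetramethoxybenzene; 7 ethyl chloroformate
Product: 9 ethyl 3-(2,3,4,6-tetramethoxyphenyl)prop-2-ynoate, via lithium acetylide 8 (not isolated)
Conditions: n-BuLi (2.05 equiv), THF, −78 °C, 1 h; then ClCO2Et (1.5 equiv), −78 °C to 0 °C
Reagents that add atoms: ethyl chloroformate 7, CCOC(=O)Cl
Why: In this second stage of the Corey–Fuchs sequence, bromine–lithium exchange, loss of LiBr with a 1,2-shift (Fritsch–Buttenberg–Wiechell type) and deprotonation give acetylide 8, whose C-acylation by the chloroformate forms C3–C4, while the near-exact charge of n-BuLi at −78 °C leaves the C5'–H between two methoxy groups unmetalated.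

Step 5
Reactants: 9 ethyl 3-(2,3,4,6-tetramethoxyphenyl)prop-2-ynoate; 2 2-bromo-4,5-dimethoxyphenol
Product: 10 ethyl (Z)-3-(2-bromo-4,5-dimethoxyphenoxy)-3-(2,3,4,6-tetramethoxyphenyl)prop-2-enoate
Conditions: Cs2CO3 (0.5 equiv), DMF, 80 °C
Reagents that add atoms: none
Why: Base-mediated oxa-Michael addition of a phenoxide to an arylpropiolate, the first half of the Ruhemann chromone synthesis, forms O1–C2 by anti addition, which places the aryloxy group and the ester on the same side (Z), and any E isomer can be carried on because step 7 equilibrates the geometry.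

Step 6
Reactants: 10 ethyl (Z)-3-(2-bromo-4,5-dimethoxyphenoxy)-3-(2,3,4,6-tetramethoxyphenyl)prop-2-enoate
Product: 12 (Z)-3-(2-bromo-4,5-dimethoxyphenoxy)-3-(2,3,4,6-tetramethoxyphenyl)prop-2-enoic acid, via lithium carboxylate 11 (not isolated)
Conditions: LiOH·H2O (3 equiv), THF/MeOH/H2O, rt to 40 °C; then 1 M HCl to pH 3, 0 °C
Reagents that add atoms: lithium hydroxide, [Li+].[OH-]
Why: In this ester saponification (acyl–oxygen cleavage) hydroxide attacks the open ester carbonyl rather than the shielded, donor-substituted β-carbon, the aryl bromide and methyl ethers are inert to LiOH, and cold acidification to only pH 3 keeps the enol ether from hydrolysing.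

Step 7
Reactants: 12 (Z)-3-(2-bromo-4,5-dimethoxyphenoxy)-3-(2,3,4,6-tetramethoxyphenyl)prop-2-enoic acid
Product: 14 8-bromo-5,6-dimethoxy-2-(2,3,4,6-tetramethoxyphenyl)-4H-chromen-4-one, via acyl mesylate 13 (not isolated)
Conditions: P2O5/CH3SO3H (1:10 w/w), 0.03 M, rt to 40 °C; then ice
Reagents that add atoms: none
Why: P2O5/CH3SO3H dehydrates acid 12 to acyl mesylate 13, which reacts as an acylium equivalent: its acyl carbon (future C4) is attacked by the one free carbon ortho to the ether oxygen on ring A (future C4a), and loss of the ring proton restores aromaticity and gives the 4-pyranone. The closest known reaction type is the second half of the Ruhemann chromone synthesis, the intramolecular Friedel–Crafts acylation of 3-aryloxycinnamic and aryloxyfumaric acids in H2SO4, polyphosphoric acid or P2O5/CH3SO3H. Ring C closes in a six-membered exo mode (6-exo-trig at the anhydride carbonyl, 6-exo-dig if ionisation comes first) through C4a, C8a, O1, C2, C3 and C4, and no stereocentre is formed. The step needs regioselectivity between the two carbons ortho to O1: the intrinsically faster one (future C8, para to the C5 methoxy group) carries bromine, so only the carbon between O1 and the C5 methoxy group, still activated by two ortho oxygen donors, can be acylated. It also needs chemoselectivity against ring B, which is secured because C2' and C6' both bear methoxy groups (no indenone closure) and because dilution disfavours intermolecular acylation at C5'. Any E isomer is fed into the productive Z geometry by reversible protonation of the enol ether at C3, and the mild temperature should keep the C–Br bond and the peri C5 methyl ether intact.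

Step 8
Reactants: 14 8-bromo-5,6-dimethoxy-2-(2,3,4,6-tetramethoxyphenyl)-4H-chromen-4-one
Product: 15 5,6-dimethoxy-2-(2,3,4,6-tetramethoxyphenyl)-4H-chromen-4-one (5,6,2',3',4',6'-hexamethoxyflavone)
Conditions: 10% Pd/C, HCO2NH4 (3 equiv), MeOH/THF, rt to 40 °C, stopped when 14 is consumed
Reagents that add atoms: none
Why: In this catalytic transfer hydrogenolysis of an aryl bromide, zerovalent palladium inserts into C8–Br and formate supplies the hydride, which should be much faster than reduction of the trisubstituted C2–C3 double bond of the vinylogous ester shielded by the di-ortho-substituted ring B, and ammonium formate also neutralises the HBr.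

**Compound list**
1 | 3,4-dimethoxyphenol | COc1ccc(O)cc1OC | starting material
2 | 2-bromo-4,5-dimethoxyphenol | COc1cc(O)c(Br)cc1OC | intermediate
3 | 1,2,3,5-tetramethoxybenzene | COc1cc(OC)c(OC)c(OC)c1 | starting material
4 | N,N-dimethyl-(2,3,4,6-tetramethoxybenzylidene)iminium chloride | C[N+](C)=Cc1c(OC)cc(OC)c(OC)c1OC.[Cl-] | intermediate
5 | 2,3,4,6-tetramethoxybenzaldehyde | O=Cc1c(OC)cc(OC)c(OC)c1OC | intermediate
6 | 1-(2,2-dibromoethenyl)-2,3,4,6-tetramethoxybenzene | BrC(Br)=Cc1c(OC)cc(OC)c(OC)c1OC | intermediate
7 | ethyl chloroformate | CCOC(=O)Cl | starting material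
8 | lithium (2,3,4,6-tetramethoxyphenyl)acetylide | [Li]C#Cc1c(OC)cc(OC)c(OC)c1OC | intermediate
9 | ethyl 3-(2,3,4,6-tetramethoxyphenyl)prop-2-ynoate | CCOC(=O)C#Cc1c(OC)cc(OC)c(OC)c1OC | intermediate
10 | ethyl (Z)-3-(2-bromo-4,5-dimethoxyphenoxy)-3-(2,3,4,6-tetramethoxyphenyl)prop-2-enoate | COc1cc(OC)c(/C(Oc2cc(OC)c(OC)cc2Br)=C/C(=O)OCC)c(OC)c1OC | intermediate
11 | lithium (Z)-3-(2-bromo-4,5-dimethoxyphenoxy)-3-(2,3,4,6-tetramethoxyphenyl)prop-2-enoate | COc1cc(OC)c(/C(Oc2cc(OC)c(OC)cc2Br)=C/C(=O)[O-])c(OC)c1OC.[Li+] | intermediate
12 | (Z)-3-(2-bromo-4,5-dimethoxyphenoxy)-3-(2,3,4,6-tetramethoxyphenyl)prop-2-enoic acid | COc1cc(OC)c(/C(Oc2cc(OC)c(OC)cc2Br)=C/C(=O)O)c(OC)c1OC | intermediate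
13 | (Z)-3-(2-bromo-4,5-dimethoxyphenoxy)-3-(2,3,4,6-tetramethoxyphenyl)prop-2-enoic methanesulfonic anhydride | COc1cc(OC)c(/C(Oc2cc(OC)c(OC)cc2Br)=C/C(=O)OS(C)(=O)=O)c(OC)c1OC | intermediate
14 | 8-bromo-5,6-dimethoxy-2-(2,3,4,6-tetramethoxyphenyl)-4H-chromen-4-one | COc1cc(OC)c(-c2cc(=O)c3c(OC)c(OC)cc(Br)c3o2)c(OC)c1OC | intermediate
15 | 5,6-dimethoxy-2-(2,3,4,6-tetramethoxyphenyl)-4H-chromen-4-one (5,6,2',3',4',6'-hexamethoxyflavone) | COc1cc(OC)c(-c2cc(=O)c3c(OC)c(OC)ccc3o2)c(OC)c1OC | target

**Step count**
- Total step count: 8.
- Longest linear sequence: 7 (steps 2 to 8, from 3).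

**Steps most likely to fail**

1. Step 7.
   - Risk: the strong acid may protonate or acylate the brominated carbon, which is para to a methoxy group. Bromine would then be lost or would migrate to ring B, and regiocontrol would erode.
   - Further drains are lactonisation through an ortho-methoxy oxygen of ring B from the E geometry, cleavage of the peri C5 methyl ether, and intermolecular acylation at C5'.
   - Fallback (sets out from 1 and 6, comes back at 15): the polarity of ring A is inverted so that C4a reacts as a carbanion, and neither blocker nor strong acid is needed. Phenol 1 is protected with MOMCl/i-Pr2NEt as 1,2-dimethoxy-4-(methoxymethoxy)benzene F1. In F1, n-BuLi (THF, 0 °C) removes the proton between the two oxygen substituents by cooperative directed ortho-metalation and gives [2,3-dimethoxy-6-(methoxymethoxy)phenyl]lithium F2. Acetylide 8, raised from 6 as in step 4, is trapped with N-methoxy-N-methylcarbamoyl chloride to give N-methoxy-N-methyl-3-(2,3,4,6-tetramethoxyphenyl)prop-2-ynamide F3. F2 and F3 combine at −78 °C to give 1-[2,3-dimethoxy-6-(methoxymethoxy)phenyl]-3-(2,3,4,6-tetramethoxyphenyl)prop-2-yn-1-one F4. HCl in MeOH removes the acetal to give 1-(6-hydroxy-2,3-dimethoxyphenyl)-3-(2,3,4,6-tetramethoxyphenyl)prop-2-yn-1-one F5. Catalytic DMAP in DMF then closes ring C by 6-endo-dig oxa-Michael addition and gives 15 directly.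

2. Step 5.
   - Risk: conjugate addition may be sluggish, because the four methoxy donors of ring B lower the electrophilicity of the β-carbon and the ortho-bromophenoxide is hindered. Forcing temperatures invite acyl transfer from the ester to the phenoxide and decomposition.
   - Fallback (sets out from 6 and 2, comes back at 12): the acceptor is raised to the more electrophilic aldehyde oxidation level. Acetylide 8, raised from 6 as in step 4, is quenched with DMF instead of 7 to give 3-(2,3,4,6-tetramethoxyphenyl)prop-2-ynal F6. Phenol 2 adds under mild base (K2CO3, MeCN, rt) to give (Z)-3-(2-bromo-4,5-dimethoxyphenoxy)-3-(2,3,4,6-tetramethoxyphenyl)prop-2-enal F7. Pinnick oxidation (NaClO2, NaH2PO4, excess 2-methyl-2-butene, t-BuOH/H2O) gives acid 12, so step 6 is no longer needed.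

3. Step 8.
   - Risk: over-reduction, that is saturation of the C2–C3 double bond or reduction of the carbonyl on the palladium surface in competition with C–Br hydrogenolysis.
   - Fallback (sets out from 14, comes back at 15): the surface hydrogenolysis is replaced by a homolytic chain reduction (Bu3SnH, AIBN, toluene, 85 °C). The stannyl radical abstracts bromine and the C8 aryl radical takes hydrogen from the stannane, a path that offers no hydrogenation of the enone. No new isolable compound lies on this way.

**Further compounds**
F1 | step 7 | 1,2-dimethoxy-4-(methoxymethoxy)benzene | COCOc1ccc(OC)c(OC)c1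
F2 | step 7 | [2,3-dimethoxy-6-(methoxymethoxy)phenyl]lithium | COCOc1ccc(OC)c(OC)c1[Li]
F3 | step 7 | N-methoxy-N-methyl-3-(2,3,4,6-tetramethoxyphenyl)prop-2-ynamide | COc1cc(OC)c(C#CC(=O)N(C)OC)c(OC)c1OC
F4 | step 7 | 1-[2,3-dimethoxy-6-(methoxymethoxy)phenyl]-3-(2,3,4,6-tetramethoxyphenyl)prop-2-yn-1-one | COCOc1ccc(OC)c(OC)c1C(=O)C#Cc1c(OC)cc(OC)c(OC)c1OC
F5 | step 7 | 1-(6-hydroxy-2,3-dimethoxyphenyl)-3-(2,3,4,6-tetramethoxyphenyl)prop-2-yn-1-one | Oc1ccc(OC)c(OC)c1C(=O)C#Cc1c(OC)cc(OC)c(OC)c1OC
F6 | step 5 | 3-(2,3,4,6-tetramethoxyphenyl)prop-2-ynal | COc1cc(OC)c(C#CC=O)c(OC)c1OC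
F7 | step 5 | (Z)-3-(2-bromo-4,5-dimethoxyphenoxy)-3-(2,3,4,6-tetramethoxyphenyl)prop-2-enal | COc1cc(OC)c(/C(Oc2cc(OC)c(OC)cc2Br)=C/C=O)c(OC)c1OC
F0 | step 8 | none | none
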